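A direct plan would reach the succinate through a five-membered anhydride: a Wittig-type olefination would give the exo-benzylidene anhydride A1, a chiral amine would open A1 with methanol in a dynamic kinetic resolution to the half-ester A2, and asymmetric hydrogenation of the benzylidene C=C followed by deacylation would finish.
Its weakest step would be the dynamic kinetic alcoholysis meant to set C3: it has no precedent on an alkylidene succinic anhydride, it must also pick one of two carbonyl groups, and the dienolate that racemises A1 can reprotonate at the benzylidene carbon, draining material irreversibly into the achiral, fully conjugated aryl(benzyl)maleic anhydride A3.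
The olefination that makes A1 would be exposed to the same exo-to-endo double-bond shift (acid and heat are present) and to unsecured regiochemistry of phosphine addition, so A1 might never be isolated.
The hydrogenation that sets C2 would leave that centre to an untested match between catalyst and the existing, still labile C3 centre, would have to spare the prenyl alkene, and is the step one would least like to run on the most advanced material.
The aryl acetates would be put on and taken off without gain in complexity, but the plan would fail through risk, not length.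

The new route cuts the C2–C3 bond of the butanedioate chain and, separately, the aryl–prenyl bond; no ring is formed at any stage (both benzene rings are bought, and no anhydride or other ring holding C1–C4 appears).
The enabling feature: C2 and C3 are vicinal CH centres of a 1,4-dicarboxyl chain whose ester end sits on the arylacetic carbon C3 and whose free acid sits on C2, which is the pattern of an Ireland–Claisen product (a γ,δ-unsaturated 2-arylalkanoic acid) after alkene cleavage.
An (R,Z)-allylic 4-silyloxyphenylacetate rearranges through a chair, so one carbinol centre bought as (R)-but-3-yn-2-ol sets C2 and C3 together and is then excised as acetaldehyde.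
The carboxylate born in the rearrangement becomes the methyl ester and the alkene born in it becomes the free acid, so the two ends are never told apart by alcoholysis.
The prenyl group is put on last by Stille coupling at an aryl bromide, after the only oxidative step, so no hydrogenation, no C-prenylation of a phenol and no base-labile alkylidene anhydride occur.
Key step: step 7

Remark: locants C1–C4 in the text are those of the target's butanoic acid chain (C1 = CO2H, C2 = benzyl-bearing CH, C3 = aryl-bearing CH, C4 = CO2Me); compounds 1, 4, 8 and 19 are taken as commercial.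

Step 1
Reactants: 1 2-bromo-4-methylphenol
Product: 2 (2-bromo-4-methylphenoxy)(tert-butyl)dimethylsilane
Conditions: TBSCl, imidazole, DMF, 25 °C
Reagents that add atoms: tert-butyldimethylsilyl chloride CC(C)(C)[Si](C)(C)Cl
Why: Imidazole-promoted O-silylation of a phenol, which masks the acidic OH for the Grignard and enolate steps and tempers the ring towards ozone; no stereocentre is formed.

Step 2
Reactants: 2 (2-bromo-4-methylphenoxy)(tert-butyl)dimethylsilane
Product: 3 [2-bromo-4-(bromomethyl)phenoxy](tert-butyl)dimethylsilane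
Conditions: NBS, AIBN (cat.), PhCF3, 80 °C
Reagents that add atoms: N-bromosuccinimide O=C1CCC(=O)N1Br
Why: Wohl–Ziegler radical bromination, in which chain conditions in a non-polar solvent should favour the single benzylic position over the ring; no stereocentre is formed.

Step 3
Reactants: 4 (R)-but-3-yn-2-ol; 3 [2-bromo-4-(bromomethyl)phenoxy](tert-butyl)dimethylsilane
Product: 6 (R)-5-[3-bromo-4-(tert-butyldimethylsilyloxy)phenyl]pent-3-yn-2-ol, via bis(bromomagnesium) derivative 5 (not isolated)
Conditions: 4, EtMgBr (2 equiv), THF, 0 → 40 °C; then 3, CuCl (10 mol %), THF, 50 °C; aq. NH4Cl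
Reagents that add atoms: none
Why: Copper-catalysed sp–sp3 coupling of an alkynylmagnesium bromide with a benzylic bromide, in which the magnesium alkoxide should not be alkylated and the aryl bromide and the carbinol stereocentre of 4 stay untouched.

Step 4
Reactants: 6 (R)-5-[3-bromo-4-(tert-butyldimethylsilyloxy)phenyl]pent-3-yn-2-ol
Product: 7 (2R,3Z)-5-[3-bromo-4-(tert-butyldimethylsilyloxy)phenyl]pent-3-en-2-ol
Conditions: H2 (1 atm), Pd/CaCO3 poisoned with Pb(OAc)2, quinoline, EtOAc, 25 °C
Reagents that add atoms: none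
Why: Lindlar semihydrogenation adds H2 syn and should stop at the (Z)-alkene, the geometry that the chair of step 7 needs, while sparing the aryl bromide.

Step 5
Reactants: 8 4-hydroxyphenylacetic acid
Product: 10 2-[4-(tert-butyldimethylsilyloxy)phenyl]acetic acid, via bis-silylated acid 9 (not isolated)
Conditions: TBSCl (2.3 equiv), imidazole, DMF, 25 °C; then AcOH/THF/H2O, 25 °C
Reagents that add atoms: tert-butyldimethylsilyl chloride CC(C)(C)[Si](C)(C)Cl
Why: Bis-silylation followed by selective hydrolysis of the far more labile silyl ester, a standard way to a phenol-protected arylacetic acid; no stereocentre is formed.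

Step 6
Reactants: 10 2-[4-(tert-butyldimethylsilyloxy)phenyl]acetic acid; 7 (2R,3Z)-5-[3-bromo-4-(tert-butyldimethylsilyloxy)phenyl]pent-3-en-2-ol
Product: 11 (2R,3Z)-5-[3-bromo-4-(tert-butyldimethylsilyloxy)phenyl]pent-3-en-2-yl 2-[4-(tert-butyldimethylsilyloxy)phenyl]acetate
Conditions: DCC, DMAP (10 mol %), CH2Cl2, 0 → 25 °C
Reagents that add atoms: none
Why: Steglich esterification acylates the secondary allylic alcohol without breaking its C–O bond, so the (R) centre and the (Z)-alkene are carried over unchanged.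

Step 7
Reactants: 11 (2R,3Z)-5-[3-bromo-4-(tert-butyldimethylsilyloxy)phenyl]pent-3-en-2-yl 2-[4-(tert-butyldimethylsilyloxy)phenyl]acetate
Product: 15 methyl (2S,3R,4E)-3-[3-bromo-4-(tert-butyldimethylsilyloxy)benzyl]-2-[4-(tert-butyldimethylsilyloxy)phenyl]hex-4-enoate, via silyl ketene acetal 12 (not isolated), via trimethylsilyl ester 13 (not isolated), via carboxylic acid 14 (not isolated)
Conditions: LiN(SiMe3)2, Me3SiCl, THF/DMPU, −78 °C; then 25 → 60 °C; aq. citric acid; then Me3SiCHN2, PhMe/MeOH, 0 °C
Reagents that add atoms: (trimethylsilyl)diazomethane C[Si](C)(C)C=[N+]=[N-]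
Why: LiN(SiMe3)2 removes the doubly activated arylacetic proton and Me3SiCl traps the enolate on oxygen as the (Z)-silyl ketene acetal 12 (aryl cis to OSiMe3, the geometry expected for arylacetates because it keeps the aryl group conjugated and away from the alkoxy group, reinforced by the dipolar cosolvent), which on warming undergoes the [3,3]-sigmatropic Ireland–Claisen shift that forms the C2–C3 bond of the hexenoate (C3–C2 of the target) as the allylic C–O bond breaks, after which silyl ester 13 is hydrolysed and acid 14 methylated in the same operation. The closest known reaction type is the ester enolate Claisen rearrangement of secondary (Z)-allylic esters with 1,3-chirality transfer. No ring is closed; the only cyclic array is the six-membered chair transition state. The C3 centre of the hexenoate is controlled by the carbinol centre of 11: its methyl group must sit equatorial, since in the other chair it would clash 1,3-diaxially with the cis CH2Ar group, so the new bond forms on the alkene face that carries the oxygen and the (R)-carbinol should give (3R) together with an (E)-propenyl group. The C2 centre is controlled by the ketene acetal geometry, whose equatorial aryl group beside the axial CH2Ar group should give the (2S,3R) isomer, that is, aryl and benzyl anti along the chain as in the target. The step needs O- over C-silylation and a single enolate geometry, which the conjugated arylacetate and the cosolvent should secure, and chair over boat, which the acyclic (Z)-allyl unit favours.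

Step 8
Reactants: 15 methyl (2S,3R,4E)-3-[3-bromo-4-(tert-butyldimethylsilyloxy)benzyl]-2-[4-(tert-butyldimethylsilyloxy)phenyl]hex-4-enoate
Product: 18 (2S,3S)-2-[3-bromo-4-(tert-butyldimethylsilyloxy)benzyl]-3-[4-(tert-butyldimethylsilyloxy)phenyl]-4-methoxy-4-oxobutanoic acid, via ozonide 16 (not isolated), via aldehyde 17 (not isolated)
Conditions: O3, CH2Cl2, −78 °C (Sudan Red 7B end point); Me2S, −78 → 25 °C, concentrate; then NaClO2, NaH2PO4, 2-methylbut-2-ene, t-BuOH/H2O, 0 → 25 °C
Reagents that add atoms: ozone [O-][O+]=O; sodium chlorite [Na+].[O-]Cl=O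
Why: Ozonolysis cleaves the only C=C bond (the former carbinol carbon leaves as acetaldehyde) and buffered Pinnick oxidation of the crude aldehyde should give the acid without epimerising either α-centre, the change from (3R) to (2S) being one of ligand priority only.

Step 9
Reactants: 18 (2S,3S)-2-[3-bromo-4-(tert-butyldimethylsilyloxy)benzyl]-3-[4-(tert-butyldimethylsilyloxy)phenyl]-4-methoxy-4-oxobutanoic acid; 19 tributyl(3-methylbut-2-enyl)stannane
Product: 20 (2S,3S)-2-[4-(tert-butyldimethylsilyloxy)-3-(3-methylbut-2-enyl)benzyl]-3-[4-(tert-butyldimethylsilyloxy)phenyl]-4-methoxy-4-oxobutanoic acid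
Conditions: 19 (2 equiv), Pd(PPh3)4 (5 mol %), DMF, 90 °C
Reagents that add atoms: none
Why: Stille coupling of the aryl bromide with the prenylstannane should deliver mainly the linear prenyl arene and runs without base, so the acidic C3–H, the methyl ester and the free acid are not disturbed.

Step 10
Reactants: 20 (2S,3S)-2-[4-(tert-butyldimethylsilyloxy)-3-(3-methylbut-2-enyl)benzyl]-3-[4-(tert-butyldimethylsilyloxy)phenyl]-4-methoxy-4-oxobutanoic acid
Product: 21 asperteretal G2, (2S,3S)-2-[4-hydroxy-3-(3-methylbut-2-enyl)benzyl]-3-(4-hydroxyphenyl)-4-methoxy-4-oxobutanoic acid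
Conditions: Bu4NF/AcOH (1:1), THF, 0 → 25 °C; citric acid work-up
Reagents that add atoms: none
Why: Acetic acid-buffered fluoride cleaves both aryl silyl ethers under conditions neither acidic enough to cyclise the ortho-prenylphenol to a chroman nor basic enough to epimerise C3.

Compound list
1 | 2-bromo-4-methylphenol | Cc1ccc(O)c(Br)c1 | starting material
2 | (2-bromo-4-methylphenoxy)(tert-butyl)dimethylsilane | Cc1ccc(O[Si](C)(C)C(C)(C)C)c(Br)c1 | intermediate
3 | [2-bromo-4-(bromomethyl)phenoxy](tert-butyl)dimethylsilane | BrCc1ccc(O[Si](C)(C)C(C)(C)C)c(Br)c1 | intermediate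
4 | (R)-but-3-yn-2-ol | C[C@@H](O)C#C | starting material
5 | bromomagnesium (R)-4-(bromomagnesio)but-3-yn-2-olate | C[C@@H](O[Mg]Br)C#C[Mg]Br | intermediate
6 | (R)-5-[3-bromo-4-(tert-butyldimethylsilyloxy)phenyl]pent-3-yn-2-ol | C[C@@H](O)C#CCc1ccc(O[Si](C)(C)C(C)(C)C)c(Br)c1 | intermediate
7 | (2R,3Z)-5-[3-bromo-4-(tert-butyldimethylsilyloxy)phenyl]pent-3-en-2-ol | C[C@@H](O)/C=C\Cc1ccc(O[Si](C)(C)C(C)(C)C)c(Br)c1 | intermediate
8 | 4-hydroxyphenylacetic acid | OC(=O)Cc1ccc(O)cc1 | starting material
9 | tert-butyldimethylsilyl 2-[4-(tert-butyldimethylsilyloxy)phenyl]acetate | CC(C)(C)[Si](C)(C)OC(=O)Cc1ccc(O[Si](C)(C)C(C)(C)C)cc1 | intermediate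
10 | 2-[4-(tert-butyldimethylsilyloxy)phenyl]acetic acid | OC(=O)Cc1ccc(O[Si](C)(C)C(C)(C)C)cc1 | intermediate
11 | (2R,3Z)-5-[3-bromo-4-(tert-butyldimethylsilyloxy)phenyl]pent-3-en-2-yl 2-[4-(tert-butyldimethylsilyloxy)phenyl]acetate | C[C@@H](OC(=O)Cc1ccc(O[Si](C)(C)C(C)(C)C)cc1)/C=C\Cc1ccc(O[Si](C)(C)C(C)(C)C)c(Br)c1 | intermediate
12 | (Z)-trimethylsilyl ketene acetal of 11 (aryl cis to OSiMe3; (R)-carbinol and (Z)-alkene unchanged) | C[C@@H](O/C(O[Si](C)(C)C)=C/c1ccc(O[Si](C)(C)C(C)(C)C)cc1)/C=C\Cc1ccc(O[Si](C)(C)C(C)(C)C)c(Br)c1 | intermediate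
13 | trimethylsilyl (2S,3R,4E)-3-[3-bromo-4-(tert-butyldimethylsilyloxy)benzyl]-2-[4-(tert-butyldimethylsilyloxy)phenyl]hex-4-enoate | C[Si](C)(C)OC(=O)[C@H](c1ccc(O[Si](C)(C)C(C)(C)C)cc1)[C@H](Cc1ccc(O[Si](C)(C)C(C)(C)C)c(Br)c1)/C=C/C | intermediate
14 | (2S,3R,4E)-3-[3-bromo-4-(tert-butyldimethylsilyloxy)benzyl]-2-[4-(tert-butyldimethylsilyloxy)phenyl]hex-4-enoic acid | OC(=O)[C@H](c1ccc(O[Si](C)(C)C(C)(C)C)cc1)[C@H](Cc1ccc(O[Si](C)(C)C(C)(C)C)c(Br)c1)/C=C/C | intermediate
15 | methyl (2S,3R,4E)-3-[3-bromo-4-(tert-butyldimethylsilyloxy)benzyl]-2-[4-(tert-butyldimethylsilyloxy)phenyl]hex-4-enoate | COC(=O)[C@H](c1ccc(O[Si](C)(C)C(C)(C)C)cc1)[C@H](Cc1ccc(O[Si](C)(C)C(C)(C)C)c(Br)c1)/C=C/C | intermediate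
16 | methyl (2S,3S)-4-[3-bromo-4-(tert-butyldimethylsilyloxy)phenyl]-2-[4-(tert-butyldimethylsilyloxy)phenyl]-3-(5-methyl-1,2,4-trioxolan-3-yl)butanoate (ozonide of 15; mixture at the trioxolane carbons) | COC(=O)[C@H](c1ccc(O[Si](C)(C)C(C)(C)C)cc1)[C@H](Cc1ccc(O[Si](C)(C)C(C)(C)C)c(Br)c1)C1OC(C)OO1 | intermediate
17 | methyl (2S,3S)-3-[3-bromo-4-(tert-butyldimethylsilyloxy)benzyl]-2-[4-(tert-butyldimethylsilyloxy)phenyl]-4-oxobutanoate | COC(=O)[C@H](c1ccc(O[Si](C)(C)C(C)(C)C)cc1)[C@H](Cc1ccc(O[Si](C)(C)C(C)(C)C)c(Br)c1)C=O | intermediate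
18 | (2S,3S)-2-[3-bromo-4-(tert-butyldimethylsilyloxy)benzyl]-3-[4-(tert-butyldimethylsilyloxy)phenyl]-4-methoxy-4-oxobutanoic acid | COC(=O)[C@H](c1ccc(O[Si](C)(C)C(C)(C)C)cc1)[C@H](Cc1ccc(O[Si](C)(C)C(C)(C)C)c(Br)c1)C(=O)O | intermediate
19 | tributyl(3-methylbut-2-enyl)stannane | CCCC[Sn](CCCC)(CCCC)CC=C(C)C | starting material
20 | (2S,3S)-2-[4-(tert-butyldimethylsilyloxy)-3-(3-methylbut-2-enyl)benzyl]-3-[4-(tert-butyldimethylsilyloxy)phenyl]-4-methoxy-4-oxobutanoic acid | COC(=O)[C@H](c1ccc(O[Si](C)(C)C(C)(C)C)cc1)[C@H](Cc1ccc(O[Si](C)(C)C(C)(C)C)c(CC=C(C)C)c1)C(=O)O | intermediate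
21 | asperteretal G2, (2S,3S)-2-[4-hydroxy-3-(3-methylbut-2-enyl)benzyl]-3-(4-hydroxyphenyl)-4-methoxy-4-oxobutanoic acid | COC(=O)[C@H](c1ccc(O)cc1)[C@H](Cc1ccc(O)c(CC=C(C)C)c1)C(=O)O | target

Total steps: 10. Longest linear sequence: 9 steps (steps 1, 2, 3, 4, 6, 7, 8, 9, 10).

Steps most likely to fail

Step 7. A minor share of the other enolate geometry, C-silylation of the stabilised enolate, or leakage through a boat transition state would erode the anti relationship and the chirality transfer. The fallback replaces chirality transfer by catalyst control and sets out from 10 and 3. Acid 10 would be esterified with pentafluorophenol (EDC) to pentafluorophenyl 2-[4-(tert-butyldimethylsilyloxy)phenyl]acetate F1. Bromide 3 would be coupled with vinylmagnesium bromide (CuI cat.) to (4-allyl-2-bromophenoxy)(tert-butyl)dimethylsilane F2. Cross-metathesis of F2 with (Z)-but-2-ene-1,4-diyl dimethyl dicarbonate (second-generation Hoveyda–Grubbs catalyst) would give (E)-4-[3-bromo-4-(tert-butyldimethylsilyloxy)phenyl]but-2-enyl methyl carbonate F3. F1 and F3 would be joined by the known branched-selective, stereodivergent allylic alkylation of pentafluorophenyl arylacetates under cooperative catalysis by a cyclometallated iridium phosphoramidite complex (from [Ir(cod)Cl]2) and benzotetramisole. Each catalyst controls one centre, and the enantiomer of each would be chosen to give pentafluorophenyl (2S,3R)-3-[3-bromo-4-(tert-butyldimethylsilyloxy)benzyl]-2-[4-(tert-butyldimethylsilyloxy)phenyl]pent-4-enoate F4. Methanolysis in the same flask (MeOH, DMAP) would give methyl (2S,3R)-3-[3-bromo-4-(tert-butyldimethylsilyloxy)benzyl]-2-[4-(tert-butyldimethylsilyloxy)phenyl]pent-4-enoate F5. Ozonolysis of F5 under the conditions of step 8 would pass through methyl (2S,3S)-4-[3-bromo-4-(tert-butyldimethylsilyloxy)phenyl]-2-[4-(tert-butyldimethylsilyloxy)phenyl]-3-(1,2,4-trioxolan-3-yl)butanoate F6 and come back to the route at aldehyde 17.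

Step 9. The allyl unit may be transferred through its γ-carbon (giving the 1,1-dimethylallyl isomer), oxidative addition beside the bulky silyl ether may be slow, and the free acid may protodestannylate the reagent. The fallback sets out from 18 and builds the trisubstituted alkene by metathesis instead of transferring it intact. Stille coupling of 18 with allyltributylstannane (Pd(PPh3)4, DMF), which has no regiochemical ambiguity, would give (2S,3S)-2-[3-allyl-4-(tert-butyldimethylsilyloxy)benzyl]-3-[4-(tert-butyldimethylsilyloxy)phenyl]-4-methoxy-4-oxobutanoic acid F7. Cross-metathesis of F7 with 2-methylbut-2-ene (second-generation Grubbs catalyst, CH2Cl2, 40 °C) would come back to the route at 20.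

Step 8. Ozone may over-oxidise the two silyloxy-substituted rings, and the α-branched aldehyde may epimerise during the reductive work-up. The fallback sets out from 15 and uses stepwise dihydroxylation and glycol cleavage. Dihydroxylation (OsO4 cat., N-methylmorpholine N-oxide, acetone/H2O) would give methyl (2S,3S)-3-[3-bromo-4-(tert-butyldimethylsilyloxy)benzyl]-2-[4-(tert-butyldimethylsilyloxy)phenyl]-4,5-dihydroxyhexanoate F8 (mixture at C4 and C5). F8 would be cleaved without delay with NaIO4 (THF/H2O, 0 °C), before it can lactonise, coming back to the route at aldehyde 17, which the chlorite stage of step 8 then oxidises to 18.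

Further compounds
F1 | step 7 | pentafluorophenyl 2-[4-(tert-butyldimethylsilyloxy)phenyl]acetate | O=C(Cc1ccc(O[Si](C)(C)C(C)(C)C)cc1)Oc1c(F)c(F)c(F)c(F)c1F
F2 | step 7 | (4-allyl-2-bromophenoxy)(tert-butyl)dimethylsilane | C=CCc1ccc(O[Si](C)(C)C(C)(C)C)c(Br)c1
F3 | step 7 | (E)-4-[3-bromo-4-(tert-butyldimethylsilyloxy)phenyl]but-2-enyl methyl carbonate | COC(=O)OC/C=C/Cc1ccc(O[Si](C)(C)C(C)(C)C)c(Br)c1
F4 | step 7 | pentafluorophenyl (2S,3R)-3-[3-bromo-4-(tert-butyldimethylsilyloxy)benzyl]-2-[4-(tert-butyldimethylsilyloxy)phenyl]pent-4-enoate | O=C(Oc1c(F)c(F)c(F)c(F)c1F)[C@H](c1ccc(O[Si](C)(C)C(C)(C)C)cc1)[C@H](Cc1ccc(O[Si](C)(C)C(C)(C)C)c(Br)c1)C=C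
F5 | step 7 | methyl (2S,3R)-3-[3-bromo-4-(tert-butyldimethylsilyloxy)benzyl]-2-[4-(tert-butyldimethylsilyloxy)phenyl]pent-4-enoate | COC(=O)[C@H](c1ccc(O[Si](C)(C)C(C)(C)C)cc1)[C@H](Cc1ccc(O[Si](C)(C)C(C)(C)C)c(Br)c1)C=C
F6 | step 7 | methyl (2S,3S)-4-[3-bromo-4-(tert-butyldimethylsilyloxy)phenyl]-2-[4-(tert-butyldimethylsilyloxy)phenyl]-3-(1,2,4-trioxolan-3-yl)butanoate | COC(=O)[C@H](c1ccc(O[Si](C)(C)C(C)(C)C)cc1)[C@H](Cc1ccc(O[Si](C)(C)C(C)(C)C)c(Br)c1)C1OCOO1
F7 | step 9 | (2S,3S)-2-[3-allyl-4-(tert-butyldimethylsilyloxy)benzyl]-3-[4-(tert-butyldimethylsilyloxy)phenyl]-4-methoxy-4-oxobutanoic acid | COC(=O)[C@H](c1ccc(O[Si](C)(C)C(C)(C)C)cc1)[C@H](Cc1ccc(O[Si](C)(C)C(C)(C)C)c(CC=C)c1)C(=O)O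
F8 | step 8 | methyl (2S,3S)-3-[3-bromo-4-(tert-butyldimethylsilyloxy)benzyl]-2-[4-(tert-butyldimethylsilyloxy)phenyl]-4,5-dihydroxyhexanoate | COC(=O)[C@H](c1ccc(O[Si](C)(C)C(C)(C)C)cc1)[C@H](Cc1ccc(O[Si](C)(C)C(C)(C)C)c(Br)c1)C(O)C(C)O
A1 | direct plan | rac-(E)-3-(4-acetoxyphenyl)-4-[4-acetoxy-3-(3-methylbut-2-enyl)benzylidene]dihydrofuran-2,5-dione | CC(=O)Oc1ccc(cc1)C1C(=O)OC(=O)/C1=C/c1ccc(OC(C)=O)c(CC=C(C)C)c1
A2 | direct plan | (2E,3R)-3-(4-acetoxyphenyl)-2-[4-acetoxy-3-(3-methylbut-2-enyl)benzylidene]-4-methoxy-4-oxobutanoic acid | COC(=O)[C@H](c1ccc(OC(C)=O)cc1)/C(C(=O)O)=C\c1ccc(OC(C)=O)c(CC=C(C)C)c1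
A3 | direct plan | 3-(4-acetoxyphenyl)-4-[4-acetoxy-3-(3-methylbut-2-enyl)benzyl]furan-2,5-dione | CC(=O)Oc1ccc(cc1)C1=C(Cc2ccc(OC(C)=O)c(CC=C(C)C)c2)C(=O)OC1=O
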